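**Plan**

- Retrosynthesis: the two phenols are unmasked last (O–CH3 bonds). The butenolide is then cut at its C3=C4 double bond and at the lactone O1–C2 bond, which removes a two-carbon ketenylidene unit (Ph3P=C=C=O).
- The feature that allows this: O1–C5(=CH–Ar)–C4(Ar) of the furanone ring is the Z-enol of an aryl benzyl 1,2-diketone. C4 is its ketone carbon and O1 its enol oxygen, held on neighbouring carbons and ready to be bridged by C2–C3.
- That α-hydroxychalcone is cut at its Cα=Cβ bond (crossed aldol) into 3,5-dibromo-4-methoxybenzaldehyde and a THP-protected α-hydroxy aryl ketone. The ketone comes from 3',5'-dibromo-4'-hydroxyacetophenone by O-methylation and α-hydroxylation.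
- Forward: the three-carbon chain ArCO–C(O)=CH–Ar is joined first. The only new ring, the lactone, is then closed by enol O-acylation and intramolecular Wittig olefination in one operation, and BBr3 frees the phenols.
- Stereochemistry: there is no stereocentre. The Z exocyclic alkene is the enol double bond of the α-hydroxychalcone (aryl trans to aroyl, thermodynamic), carried unchanged into the ring.

Key step: step 5

Remark: the benzyl aryl 1,2-diketone is drawn and used as its chelated Z-enol (α-hydroxychalcone), the tautomer expected to dominate; the phenols are carried as methyl ethers because free phenols would add to the ketenylidene ylide.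

**Route**

Step 1
Reactants: 1 1-(3,5-dibromo-4-hydroxyphenyl)ethanone
Product: 2 1-(3,5-dibromo-4-methoxyphenyl)ethanone
Conditions: MeI, K2CO3, DMF, rt
Reagents that add atoms: iodomethane, CI
Why: Williamson O-methylation of an acidic 2,6-dibromophenol, whose phenoxide forms with K2CO3 while the methyl ketone is not enolised under these conditions.

Step 2
Reactants: 2 1-(3,5-dibromo-4-methoxyphenyl)ethanone
Product: 4 1-(3,5-dibromo-4-methoxyphenyl)-2-hydroxyethanone, via hydroxy dimethyl ketal 3 (not isolated)
Conditions: PhI(OAc)2, KOH, MeOH, 0 °C to rt; then 2 M HCl, THF, rt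
Reagents that add atoms: methanol, CO (the two OMe groups of 3); water, O (the carbonyl oxygen of 4)
Why: Moriarty α-hydroxylation, in which the enolate attacks the hypervalent iodine reagent, methoxide adds to the carbonyl, iodobenzene leaves through a methoxy epoxide that methanol opens to the α-hydroxy dimethyl ketal, and dilute acid then unmasks the ketone.

Step 3
Reactants: 4 1-(3,5-dibromo-4-methoxyphenyl)-2-hydroxyethanone
Product: 5 1-(3,5-dibromo-4-methoxyphenyl)-2-(tetrahydro-2H-pyran-2-yloxy)ethanone (racemic)
Conditions: 3,4-dihydro-2H-pyran, PPTS (cat.), CH2Cl2, rt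
Reagents that add atoms: 3,4-dihydro-2H-pyran, C1=COCCC1
Why: acid-catalysed acetalisation of a primary alcohol gives a base-stable THP ether, so the α-oxygen survives the basic condensation and the free α-hydroxy ketone is never exposed to base; the acetal carbon is racemic and is removed later.

Step 4
Reactants: 5 1-(3,5-dibromo-4-methoxyphenyl)-2-(tetrahydro-2H-pyran-2-yloxy)ethanone; 6 3,5-dibromo-4-methoxybenzaldehyde
Product: 8 (Z)-1,3-bis(3,5-dibromo-4-methoxyphenyl)-2-hydroxyprop-2-en-1-one, via THP-protected chalcone 7 (not isolated)
Conditions: KOH (30 mol %), EtOH, 0 °C to rt; then HCl in EtOH to pH 1, rt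
Reagents that add atoms: none
Why: Claisen–Schmidt condensation of an α-alkoxy acetophenone with a non-enolisable, electron-poor aldehyde followed by E1cB dehydration should give the α-alkoxy enone with aryl trans to aroyl, and acid ethanolysis of the enol THP acetal then releases the chelated Z-enol, whose geometry is thermodynamic because it can equilibrate through the diketo tautomer.

Step 5
Reactants: 8 (Z)-1,3-bis(3,5-dibromo-4-methoxyphenyl)-2-hydroxyprop-2-en-1-one
Product: 10 (5Z)-4-(3,5-dibromo-4-methoxyphenyl)-5-[(3,5-dibromo-4-methoxyphenyl)methylidene]furan-2(5H)-one, via enol ester ylide 9 (not isolated)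
Conditions: Ph3P=C=C=O (1.2 equiv), toluene, rt to 110 °C, N2
Reagents that add atoms: (triphenylphosphoranylidene)ketene, O=C=C=P(c1ccccc1)(c1ccccc1)c1ccccc1
Why: Proposed new method: the acidic, chelated enol O–H of 8 should protonate the ylide carbon of Ph3P=C=C=O and the enolate oxygen should then add to the ketene carbon to give the enol ester ylide 9, whose ester-stabilised ylide carbon attacks the neighbouring aryl ketone and, through the oxaphosphetane, expels Ph3P=O to form the C3=C4 bond. The closest known reaction types are the addition/intramolecular Wittig butenolide synthesis from α-hydroxy ketones and this ylide and the analogous 2-pyranone and coumarin syntheses from enolised 1,3-diketones and ortho-hydroxyaryl ketones; new here is the enol of a 1,2-diketone as the O–H partner, which should deliver the 5-ylidene butenolide directly. The lactone ring closes by a 5-exo-trig attack of the ylide carbon on the ketone carbonyl. No stereocentre is formed, and the Z geometry of the exocyclic alkene is that of the enol double bond of 8 (aryl cis to the enol oxygen), which the reaction does not touch and which is also the less strained geometry of the product. The step needs O-acylation over C-acylation of the ambident enolate and carbonyl olefination over conjugate addition: the hard ketene carbon favours the oxygen terminus, and attack at the benzylidene carbon would be a disfavoured 5-endo-trig closure. The methyl ethers leave no other O–H group for the ylide.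

Step 6
Reactants: 10 (5Z)-4-(3,5-dibromo-4-methoxyphenyl)-5-[(3,5-dibromo-4-methoxyphenyl)methylidene]furan-2(5H)-one
Product: 11 rubrolide A, (5Z)-4-(3,5-dibromo-4-hydroxyphenyl)-5-[(3,5-dibromo-4-hydroxyphenyl)methylidene]furan-2(5H)-one
Conditions: BBr3 (6 equiv), CH2Cl2, −78 °C to rt; then H2O
Reagents that add atoms: none
Why: BBr3 cleavage of aryl methyl ethers (boron–oxygen complexation, then bromide attack at methyl) should free both phenols, while the lactone, the aryl bromides and the thermodynamically preferred Z-alkene should survive at or below room temperature.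

**Compound list**

1 | 1-(3,5-dibromo-4-hydroxyphenyl)ethanone | CC(=O)c1cc(Br)c(O)c(Br)c1 | starting material
2 | 1-(3,5-dibromo-4-methoxyphenyl)ethanone | CC(=O)c1cc(Br)c(OC)c(Br)c1 | intermediate
3 | 2-(3,5-dibromo-4-methoxyphenyl)-2,2-dimethoxyethanol (not isolated) | COC(CO)(OC)c1cc(Br)c(OC)c(Br)c1 | intermediate
4 | 1-(3,5-dibromo-4-methoxyphenyl)-2-hydroxyethanone | O=C(CO)c1cc(Br)c(OC)c(Br)c1 | intermediate
5 | 1-(3,5-dibromo-4-methoxyphenyl)-2-(tetrahydro-2H-pyran-2-yloxy)ethanone (racemic) | O=C(COC1CCCCO1)c1cc(Br)c(OC)c(Br)c1 | intermediate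
6 | 3,5-dibromo-4-methoxybenzaldehyde | O=Cc1cc(Br)c(OC)c(Br)c1 | starting material
7 | (Z)-1,3-bis(3,5-dibromo-4-methoxyphenyl)-2-(tetrahydro-2H-pyran-2-yloxy)prop-2-en-1-one (racemic, not isolated) | O=C(c1cc(Br)c(OC)c(Br)c1)/C(OC1CCCCO1)=C/c1cc(Br)c(OC)c(Br)c1 | intermediate
8 | (Z)-1,3-bis(3,5-dibromo-4-methoxyphenyl)-2-hydroxyprop-2-en-1-one | O=C(c1cc(Br)c(OC)c(Br)c1)/C(O)=C/c1cc(Br)c(OC)c(Br)c1 | intermediate
9 | (Z)-1,3-bis(3,5-dibromo-4-methoxyphenyl)-3-oxoprop-1-en-2-yl (triphenylphosphoranylidene)acetate (not isolated) | O=C(c1cc(Br)c(OC)c(Br)c1)/C(OC(=O)C=P(c1ccccc1)(c1ccccc1)c1ccccc1)=C/c1cc(Br)c(OC)c(Br)c1 | intermediate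
10 | (5Z)-4-(3,5-dibromo-4-methoxyphenyl)-5-[(3,5-dibromo-4-methoxyphenyl)methylidene]furan-2(5H)-one | O=C1C=C(c2cc(Br)c(OC)c(Br)c2)/C(=C/c2cc(Br)c(OC)c(Br)c2)O1 | intermediate
11 | rubrolide A, (5Z)-4-(3,5-dibromo-4-hydroxyphenyl)-5-[(3,5-dibromo-4-hydroxyphenyl)methylidene]furan-2(5H)-one | O=C1C=C(c2cc(Br)c(O)c(Br)c2)/C(=C/c2cc(Br)c(O)c(Br)c2)O1 | target

**Step count and risks**

Total step count: 6. Longest linear sequence: 6 steps (1 to 11); aldehyde 6 enters unchanged at step 4.

Steps most likely to fail:

Step 5. O-acylation of the enol may be slow or may lose to C-acylation of the ambident enolate, and the stabilised ylide may olefinate the conjugated aryl ketone too sluggishly, so that the enol ester ylide hydrolyses or oligomerises before it closes. The fallback sets out from 4 and returns at 10. The α-hydroxy ketone 4 is heated with Ph3P=C=C=O in toluene, the known butenolide annulation of α-hydroxy ketones. This gives the ester ylide 2-(3,5-dibromo-4-methoxyphenyl)-2-oxoethyl (triphenylphosphoranylidene)acetate F1, which closes by intramolecular Wittig reaction to 4-(3,5-dibromo-4-methoxyphenyl)furan-2(5H)-one F2. The exocyclic alkene is then installed separately by vinylogous aldol condensation of F2 with aldehyde 6 (piperidine, MeOH, rt), which should give the Z-ylidene butenolide 10 under thermodynamic control.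

Step 4. The aldol adduct may dehydrate incompletely or revert by retro-aldol cleavage, and early loss of the THP group would expose the diketone to base and air (benzilic-type rearrangement, oxidative cleavage). The fallback sets out from 2 and 6 and returns at 8, with no α-oxygenated ketone. Claisen–Schmidt condensation of 2 with 6 (NaOH, EtOH) should give (E)-1,3-bis(3,5-dibromo-4-methoxyphenyl)prop-2-en-1-one F3. Weitz–Scheffer epoxidation (H2O2, NaOH, MeOH/THF, 0 °C) should give the racemic trans-epoxy ketone (3,5-dibromo-4-methoxyphenyl)[3-(3,5-dibromo-4-methoxyphenyl)oxiran-2-yl]methanone F4. Base-induced isomerisation of F4 (NaOH, EtOH, brief warming, then acid), by α-deprotonation and E1cB opening of the epoxide, is the classical behaviour of chalcone oxides and should give the enol 8.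

Step 2. Oxidative 1,2-aryl migration or over-oxidation may compete under the hypervalent iodine conditions, and the α-hydroxy ketone may self-condense during ketal hydrolysis. The fallback sets out from 2 and returns at 4 by a halogenation/substitution sequence. α-Bromination of 2 with CuBr2 (EtOAc/CHCl3, reflux) should give 2-bromo-1-(3,5-dibromo-4-methoxyphenyl)ethanone F5. Displacement with HCO2Na (EtOH/H2O, reflux) should give 2-(3,5-dibromo-4-methoxyphenyl)-2-oxoethyl formate F6, which is solvolysed in the same pot to 4.

**Further compounds**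

F1 | step 5 | 2-(3,5-dibromo-4-methoxyphenyl)-2-oxoethyl (triphenylphosphoranylidene)acetate | O=C(COC(=O)C=P(c1ccccc1)(c1ccccc1)c1ccccc1)c1cc(Br)c(OC)c(Br)c1
F2 | step 5 | 4-(3,5-dibromo-4-methoxyphenyl)furan-2(5H)-one | O=C1C=C(c2cc(Br)c(OC)c(Br)c2)CO1
F3 | step 4 | (E)-1,3-bis(3,5-dibromo-4-methoxyphenyl)prop-2-en-1-one | O=C(/C=C/c1cc(Br)c(OC)c(Br)c1)c1cc(Br)c(OC)c(Br)c1
F4 | step 4 | trans-(3,5-dibromo-4-methoxyphenyl)[3-(3,5-dibromo-4-methoxyphenyl)oxiran-2-yl]methanone (racemic, one enantiomer drawn) | O=C([C@H]1O[C@@H]1c1cc(Br)c(OC)c(Br)c1)c1cc(Br)c(OC)c(Br)c1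
F5 | step 2 | 2-bromo-1-(3,5-dibromo-4-methoxyphenyl)ethanone | O=C(CBr)c1cc(Br)c(OC)c(Br)c1
F6 | step 2 | 2-(3,5-dibromo-4-methoxyphenyl)-2-oxoethyl formate | O=COCC(=O)c1cc(Br)c(OC)c(Br)c1
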